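(The data were generated by integration from invented constants, and the scatter is random.)

In the south-west run, [second end groups] of 0.098 M nearly matches the first portion of first end groups, 0.100 M, and 2.00 min later 13% of the charge is left. For an equal pair consumed one for one, the rate goes as the square of what is left, so the start amount over the amount left, minus one, grows in step with time. That reading gives τ = 0.703 min, the coupling time, in which an equal pair at portion strength loses half.

in all of them: first end groups 0.20 M (in portions, 2)

| charge | second end groups | remark | time |
|---|---|---|---|
| south-west | 0.098 M | run made earlier; portions every 8.0 min |  |
| north-east | 0.15 M | run made earlier; portions every 8.0 min |  |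
| flask | 0.196 M | the portions of first end groups follow each other after 8.0 min, the first at the start | 15 min |

| run | time / min | links / % | first end groups / % | side product / % |
|---|---|---|---|---|
| south-west | 2.00 | 36 | 13 | 0 |
| south-west | 4.00 | 43 | 6 | 1 |
| south-west | 5.00 | 46 | 7 | 2 |
| south-west | 8.00 | 47 | 1 | 0 |
| south-west | 10.0 | 50 | 52 | 1 |
| north-east | 2.00 | 47 | 4 | 0 |
| north-east | 4.00 | 46 | 0 | 2 |
| north-east | 5.00 | 52 | 2 | 0 |
| north-east | 8.00 | 47 | 1 | 1 |
| north-east | 10.0 | 69 | 26 | 4 |

(readings scatter by 2 percentage points)

1. links present at 15 min, in percent of the first end groups charged
2. first end groups present at 15 min, in percent of the first end groups charged
3. side product present at 15 min, in percent of the first end groups charged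

- the numbers in the tables scatter by 2 percentage points (one standard deviation)

One reading is a thin ground. The north-east run, with second end groups in excess, gives 0.635 min by the form for unequal pairs, and we keep τ.

Does the first portion in the flask finish in time? The second end groups left over once that portion is spent, 0.0960 M, are a little fewer than the portion itself, so the decay time of its tail is 0.732 min, slightly longer than τ but far less than the 8.0 min interval, and by this reckoning the first end groups remaining at the second addition come to <0.001% of the charge. That portion then meets 0.0960 M of second end groups, and treating them as an equal pair leaves 4.56% after 7.00 min.

But the pair is not equal: second end groups are the limiting reagent, short by 2.00% of the charge. With that gap, the ratio of first to second end groups left climbs to 1.55, which leaves 5.63%. That is our estimate. Taking 4% of side product, the last north-east reading, from links leaves links near 90.4%.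

The forecast, calling the second stage “a near-equimolar mixture”, gives links 91%, first end groups 4.5%, below our estimate, and side product 2.5%.

The flask gives links 89.2%, first end groups 4.43% and side product 6.39%.

    first end groups + second end groups → links + released group (k = 20.0 M⁻¹ min⁻¹)
    links + released group → side product (k = 0.0460 M⁻¹ min⁻¹)

In the flask at 15.0 min, links halve by their reaction with released group in 84 min, longer than the flask's 15 min and far longer than the coupling time of 0.703 min that we read from the south-west run, while the second end groups still present halve in 3.9 min. In the neighbour flask charged with 0.33 M of second end groups, 0.130 M are over once both portions are spent, so the same reading of τ gives a decay time of 0.541 min for the second portion, and that neighbour holds 92.6% links and 0% first end groups.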